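Ring numbering used throughout: C1 is the carbinol carbon that carries the undecanoyl group, C2 and C5 are the acetoxy carbons, C3=C4 is the ring alkene.
Retrosynthesis: the ketone and the C1–OH are first traced back to an exocyclic C1=CH(decyl) alkene. The C2–O and C5–O bonds are then cut together as the adduct of O2 with a ring diene, and finally the exocyclic C=C bond is cut to cyclopentadiene and undecanal.
Forward: the five-membered carbocycle is bought as its dimer and the C11 chain is attached first by fulvene condensation. The only ring made afterwards is a peroxide bridge that is opened in the same flask, and the exocyclic alkene is oxidised last.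
Enabling feature: the oxygens on C2 and C5 are cis-1,4 across the C3=C4 alkene of the cyclopentene ring, and C1 with its acyl carbon is an oxidised exocyclic alkene. The C16 skeleton is therefore 6-decylfulvene whose locked s-cis ring diene has taken up singlet oxygen.
Stereochemistry: C2 and C5 become cis in the suprafacial [4+2]; C1 is set by osmylation on the face away from both acetates. The target is meso (mirror plane through C1 and the midpoint of C3=C4), so no absolute control is needed.

Key step: step 3

Remark: every chiral intermediate of the route is racemic and is drawn as one enantiomer; both enantiomers end in the same meso target.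

Step 1
Reactants: 1 endo-dicyclopentadiene
Product: 2 cyclopenta-1,3-diene
Conditions: neat, 170–180 °C, slow distillation through a Vigreux column, receiver at −78 °C, used the same day
Reagents that add atoms: none
Why: Thermal retro-Diels–Alder reaction, in which each molecule of the dimer splits into two molecules of the low-boiling monomer, which is distilled off before it can re-dimerise.

Step 2
Reactants: 2 cyclopenta-1,3-diene (2 equiv); 3 undecanal
Product: 4 6-decylfulvene
Conditions: pyrrolidine (15 mol %), MeOH/H2O 4:1, 0 °C to rt, argon, dark; product kept cold and used promptly
Reagents that add atoms: none
Why: Amine-mediated fulvene condensation (Thiele-type fulvene synthesis run through the pyrrolidine iminium ion of the aldehyde), in which cyclopentadienide adds to the iminium carbon and loss of pyrrolidine gives the exocyclic alkene, the aldehyde oxygen leaving as water and no stereocentre being created.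

Step 3
Reactants: 4 6-decylfulvene
Product: 6 cis-2-undecylidenecyclopent-4-ene-1,3-diol (racemic), via endoperoxide 5 (not isolated)
Conditions: O2 (1 atm), 5,10,15,20-tetraphenylporphyrin (0.5 mol %), thiourea (1.5 equiv), MeOH (2 % H2O)/CH2Cl2 4:1, hν (visible, >450 nm), −40 °C; then dark, −40 to 0 °C; neutral work-up
Reagents that add atoms: dioxygen (as singlet oxygen), O=O
Why: Singlet oxygen, formed by energy transfer from the excited porphyrin, adds in a concerted suprafacial [4π+2π] cycloaddition to the two termini of the fulvene ring diene; the closest known reaction type is the sensitised photooxygenation of cyclopentadienes and fulvenes to 2,3-dioxabicyclo[2.2.1]heptenes with thiourea reduction in the same pot. This one event forms both C–O bonds and closes the peroxide bridge of 5, that is the six-membered 3,6-dihydro-1,2-dioxine ring and the five-membered 1,2-dioxolane ring of the bicycle, both by cycloaddition and not by a stepwise exo or endo cyclisation. The two new stereocentres are the bridgehead carbons, and they must be cis because the two-atom O–O bridge can span only one face of the planar ring; the fulvene is achiral with equivalent faces, so 5 is racemic. Thiourea then attacks only the O–O bond, so both C–O bonds keep their configuration and diol 6 carries the ring alkene and the exocyclic alkene in their final positions. The selectivity required is periselectivity for [4+2] at the ring diene over an ene reaction at the allylic CH2 of the chain or attack at the exocyclic bond, and it is secured because the ring diene is locked s-cis whereas the exocyclic alkene is s-trans to both ring double bonds. Low temperature with the reductant already present keeps the labile endoperoxide from rearranging before it is reduced.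

Step 4
Reactants: 6 cis-2-undecylidenecyclopent-4-ene-1,3-diol
Product: 7 cis-2-undecylidenecyclopent-4-ene-1,3-diyl diacetate (racemic)
Conditions: Ac2O (2.5 equiv), pyridine (4 equiv), 4-(dimethylamino)pyridine (5 mol %), CH2Cl2, 0 °C
Reagents that add atoms: acetic anhydride, CC(=O)OC(C)=O
Why: Nucleophile-catalysed acylation of two secondary allylic alcohols under basic, non-ionising conditions, which touches no stereocentre and installs the final acetates that also shield one face of the ring.

Step 5
Reactants: 7 cis-2-undecylidenecyclopent-4-ene-1,3-diyl diacetate
Product: 8 2-hydroxy-2-(1-hydroxyundecyl)cyclopent-4-ene-1,3-diyl diacetate (racemic; acetates cis to each other; ring hydroxyl trans to both)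
Conditions: OsO4 (1 mol %), hydroquinidine 1,4-phthalazinediyl diether and hydroquinine 1,4-phthalazinediyl diether (2.5 mol % each), NMO (1.05 equiv), acetone/H2O 10:1, 0 °C, stopped at partial conversion, recovered 7 recycled
Reagents that add atoms: osmium tetroxide, O=[Os](=O)(=O)=O (transfers both oxygens, catalytic); N-methylmorpholine N-oxide (NMO), C[N+]1([O-])CCOCC1 (reoxidant, net source of one oxygen); water, O (net source of the other oxygen when the cyclic OsO4 adduct is hydrolysed)
Why: Ligand-accelerated catalytic syn-dihydroxylation (Upjohn/Sharpless type), in which the electrophilic amine-bound OsO4 should prefer the more electron-rich trisubstituted exocyclic alkene to the cis-disubstituted ring alkene (a class the phthalazine ligands accelerate poorly) and add in a [3+2] sense to the face opposite the two allylic acetoxy groups, which places the tertiary hydroxyl trans to both acetates and, by syn addition, fixes the side-chain carbinol; the two pseudoenantiomeric ligands are taken in equal amounts because 7 is racemic, and the near-neutral NMO medium guards against acetyl migration.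

Step 6
Reactants: 8 2-hydroxy-2-(1-hydroxyundecyl)cyclopent-4-ene-1,3-diyl diacetate
Product: 9 meso-2-hydroxy-2-undecanoylcyclopent-4-ene-1,3-diyl diacetate (acetates cis to each other and trans to the tertiary hydroxyl; target CNP0208983.3)
Conditions: 2-iodoxybenzoic acid (IBX, 1.5 equiv), DMSO, rt
Reagents that add atoms: none
Why: Hypervalent-iodine oxidation of a secondary alcohol, a reagent class known to turn 1,2-diols into α-hydroxy ketones without C–C cleavage, under neutral conditions that leave the tertiary alcohol, the allylic acetates and the ring alkene untouched; it removes the side-chain stereocentre, so both enantiomers of 8 give the one meso product.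

Compound list
1 | endo-dicyclopentadiene (racemic, one enantiomer drawn) | C1C=C[C@H]2[C@@H]1[C@@H]3C[C@H]2C=C3 | starting material
2 | cyclopenta-1,3-diene | C1C=CC=C1 | intermediate
3 | undecanal | CCCCCCCCCCC=O | starting material
4 | 6-decylfulvene (5-undecylidenecyclopenta-1,3-diene) | CCCCCCCCCCC=C1C=CC=C1 | intermediate
5 | 7-undecylidene-2,3-dioxabicyclo[2.2.1]hept-5-ene (endoperoxide; racemic, one enantiomer drawn) | CCCCCCCCCC/C=C1\[C@@H]2C=C[C@H]1OO2 | intermediate
6 | cis-2-undecylidenecyclopent-4-ene-1,3-diol (racemic, one enantiomer drawn) | CCCCCCCCCC/C=C1\[C@@H](O)C=C[C@H]1O | intermediate
7 | cis-2-undecylidenecyclopent-4-ene-1,3-diyl diacetate (racemic, one enantiomer drawn) | CCCCCCCCCC/C=C1\[C@@H](OC(C)=O)C=C[C@H]1OC(C)=O | intermediate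
8 | 2-hydroxy-2-(1-hydroxyundecyl)cyclopent-4-ene-1,3-diyl diacetate (acetates cis, ring hydroxyl trans to both, side-chain carbinol as set by syn addition; racemic, one enantiomer drawn) | CCCCCCCCCC[C@@H](O)[C@@]1(O)[C@@H](OC(C)=O)C=C[C@H]1OC(C)=O | intermediate
9 | meso-2-hydroxy-2-undecanoylcyclopent-4-ene-1,3-diyl diacetate (acetates cis to each other, trans to the tertiary hydroxyl, cis to the undecanoyl group) | CCCCCCCCCCC(=O)[C@@]1(O)[C@@H](OC(C)=O)C=C[C@H]1OC(C)=O | target

Total step count: 6. Longest linear sequence: 6 steps (1 → 2 → 4 → 6 → 7 → 8 → 9); undecanal 3 enters in step 2.

Steps most likely to fail

Step 5. The osmylation may discriminate too weakly between the exocyclic and the ring alkene, so that over-oxidation sets in before conversion is useful, or an acetyl group may migrate to the new side-chain hydroxyl. The fallback sets out from 7 and replaces the two-oxygen transfer by a one-oxygen transfer with a reagent more sensitive to alkene substitution. Epoxidation with mCPBA (NaHCO3-buffered CH2Cl2, 0 °C) should occur at the trisubstituted exocyclic alkene from the acetate-free face and give 2-decyl-1-oxaspiro[2.4]hept-5-ene-4,7-diyl diacetate F1, with the epoxide oxygen trans to both acetates. The epoxide is then opened oxidatively in DMSO under BF3·OEt2 activation: DMSO attacks the secondary epoxide carbon, and i-Pr2NEt collapses the alkoxysulfonium ion to the ketone (a Kornblum-type oxidation of an epoxide). The C1–O bond is never broken, so the tertiary carbinol keeps its configuration. DMSO is used as solvent so that it outcompetes the neighbouring acetates as nucleophile. The detour returns to the route at 9 and bypasses 8.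

Step 3. The endoperoxide may rearrange (or the fulvene may be consumed by an ene pathway) faster than thiourea reduces the O–O bond at low temperature, and the doubly allylic diol may ionise during isolation. The fallback sets out from 4 and keeps the same cycloaddition but unravels the peroxide in two redox stages. The photooxygenation is run without thiourea in CH2Cl2 at −78 °C with the same sensitiser, and the cold solution of 5 is treated with Et3N. Removal of a bridgehead hydrogen with O–O scission (Kornblum–DeLaMare rearrangement) should give (Z)-4-hydroxy-5-undecylidenecyclopent-2-en-1-one F2 and its geometric isomer (E)-4-hydroxy-5-undecylidenecyclopent-2-en-1-one F3, according to which bridgehead is deprotonated. Luche reduction of the mixture (NaBH4, CeCl3·7H2O, MeOH, −78 °C) is expected to deliver hydride 1,2 and anti to the existing hydroxyl. Both isomers then converge on the cis-diol, and the route is rejoined at 6; any trans-diol would be removed at the stage of 7.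

Step 6. The oxidation may be accompanied by cleavage of the glycol C–C bond, by an α-ketol shift with ring expansion, or by acetyl migration in 8 before the carbinol is oxidised. The fallback sets out from 7 and avoids the free diol altogether. A RuO4-catalysed ketohydroxylation (RuCl3 1 mol %, KHSO5 as 2KHSO5·KHSO4·K2SO4, NaHCO3, EtOAc/MeCN/H2O, rt, short contact time) should add to the exocyclic alkene from the acetate-free face. The cyclic RuO4 adduct is oxidised in place, so the tertiary carbon emerges as the alcohol and the secondary carbon as the ketone. The route is rejoined at 9, and no compound outside the compound list is made (F0).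

Further compounds
F1 | step 5 | 2-decyl-1-oxaspiro[2.4]hept-5-ene-4,7-diyl diacetate (epoxide oxygen trans to both acetates; racemic, one enantiomer drawn) | CCCCCCCCCC[C@H]1O[C@@]12[C@@H](OC(C)=O)C=C[C@H]2OC(C)=O
F2 | step 3 | (Z)-4-hydroxy-5-undecylidenecyclopent-2-en-1-one (racemic, one enantiomer drawn) | CCCCCCCCCC/C=C1\C(=O)C=C[C@H]1O
F3 | step 3 | (E)-4-hydroxy-5-undecylidenecyclopent-2-en-1-one (racemic, one enantiomer drawn) | CCCCCCCCCC/C=C1\[C@@H](O)C=CC1=O
F0 | step 6 | none | none
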